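## The problem

Squamatic acid 25 is a depside in which an aryl ester joins C1 of ring A (a 2-hydroxy-4-methoxy-6-methylbenzoyl unit with a carboxyl group at C3) to the C4' oxygen of ring B (2,4-dihydroxy-3,6-dimethylbenzoic acid, numbered from its carboxyl carbon C1'). There is no stereocentre, so the difficulty is purely regiochemical: ring A carries five substituents in fixed order, with C2 OH, the C3 carboxyl carbon and C4 OMe on three adjacent carbons and only C5 left as CH. A late electrophilic introduction of the C3 carbon would have to distinguish C3 from C5 and from C5' of ring B, so this carbon should arrive with the ring. Ring B is simpler: it is 2,5-dimethylresorcinol 1 plus one carboxyl, its C2' OH is chelated and sluggish, and its C4' OH is the one to be acylated. The sensitive features are the depside ester (cleaved or transposed by hydroxide, alkoxide and amines), the two salicylic acid units (decarboxylation on heating in acid) and two electron-rich rings with free positions that halogenate easily, so the last step must be neutral. The feature that invites the key step is that C2(OH)–C3(C)–C4(OMe) of ring A maps onto a ketene carbonyl carbon followed by the two carbons of a methoxyalkyne, while C5(H)–C6(CH3)–C1(CO2Ar) maps onto the alkenyl part of a vinylketene. Ring A can therefore be assembled from two acyclic partners, with every substituent placed by connectivity and the depside ester already present.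

## Retrosynthesis

**Final deprotection.** The last bond cut is the benzyl C–O bond of the ring B ester, so 25 comes from monobenzyl ester 24. Hydrogenolysis is preferred over any hydrolytic unmasking because it is neutral and leaves the depside ester and both salicylic acids alone. The forward step only has to be clean.

**Oxidation level at C3.** The C3 carboxyl of 24 is traced through aldehyde 23 and benzylic alcohol 22 to silyl ether 21. The carboxyl is not carried through the ring construction, because an alkyne bearing both an alkoxy group and a carboxyl is a push-pull system too electron-poor to add to a ketene. A siloxymethyl group keeps the alkyne nucleophilic and is inert to light and heat. The price is three functional-group steps that must spare the aryl ester and the free positions C5 and C5'.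

**Ring A (key disconnection).** In 21 the bonds C2–C3, C4–C5 and C1–C2 are cut, which dissects ring A into diazo enone 11 and methoxyalkyne 16. The neighbouring cuts are esterification of a preformed ring A acid, or substitution on a preformed depside. Against them, this cut creates the contiguous OH/C/OMe triad in one operation, with regiochemistry set by the polarization of the alkyne, and makes C5 the CH by construction. The precursors are much simpler: 11 holds only ring B and a five-carbon chain, and 16 is a three-carbon alkyne. The forward reaction asks for Wolff rearrangement of 11 to vinylketene 17, regioselective 2+2 addition of 16, and electrocyclic opening and closure, all in the presence of the aryl ester. The C2' hydroxyl of ring B is left free. It is hydrogen-bonded to the benzyl ester carbonyl and flanked on both sides, exactly like the C2 hydroxyl that the step itself creates. Masking it would cost three steps, since the more reactive C4' hydroxyl would have to be blocked first, and would remove no liability that 21 does not already have.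

**Diazo enone.** 11 is cut at the C–N bond of the diazo group to methyl ketone 9 (diazo transfer by way of trifluoroacetyl diketone 10). 9 is cut at its C2=C3 double bond to phosphorane 8 and diketone 6. 8 is cut at the P–C and ester C–O bonds to bromoacetate 5, and hence to phenol 3 and acid bromide 4. Diazo transfer is chosen over acylation of a diazoalkane by an acid chloride, because a diazoalkane would add across the enedioate double bond. The Wittig reaction with the symmetric, activated diketone 6 fixes the trisubstituted E alkene and needs no regiocontrol. The forward steps require 4'-O-selective acylation of 3, E-selective olefination, and kinetic enolization of the methyl ketone of 9 without loss of the aryl ester.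

**Ring B.** 3 is cut at the benzyl ester to acid 2, and 2 at the C1'–carboxyl bond to resorcinol 1. Because C2 of 1 is blocked by a methyl group, the two remaining ring positions are equivalent and carboxylation can give only 2. The forward steps need a chelation-driven carboxylation and a carboxylate-selective benzylation.

**Alkyne.** 16 is cut at the O–Si bond and at the bond between the alkyne and its CH2 group, leading to acetylide 14 (through alkoxide 15) and a one-carbon aldehyde electrophile. 14 comes from dichlorovinyl ether 13 by elimination and chlorine–lithium exchange, and 13 from trichloroethylene 12 by base-mediated addition of the alcohol that supplies the methyl ether. The methyl ether is required because it becomes the C4 OMe of 25; an ynol ether with another alkyl group would put the wrong ether there. The forward sequence must avoid isolating the acid-sensitive propargylic alcohol, which is why 15 is silylated in the flask.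

## Roads not taken

**Alternative 1:** acylketene capture and biomimetic aldol aromatization.
- **Cut:** the depside C–O bond and the C1–C6 bond of ring A together, unravelling ring A to the diketo-dioxinone A2.
- **Forward key step:** heating A2 with phenol 3 would unmask its acylketene by cycloreversion. The C4' hydroxyl would trap it as aryl 3,5,7-trioxooctanoate A3, and intramolecular aldol condensation with dehydration would give the orsellinate depside A1.
- **Merits:** depside ester and ring A are formed together from the same ring B phenol 3, with no diazo compound, no photochemistry and no protecting group on ring A.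
- **Weak points:** A1 lacks both the C3 carbon and the 4-O-methyl group. The methylation is manageable, since only the C4 OH is unchelated. The C3 carbon would then have to be placed between two oxygens by electrophilic substitution on a depside with three activated free positions (C3, C5, C5'). In A3 the aryloxy group is also a good leaving group, so Claisen-type cyclization with expulsion of 3 competes with the aldol.
- **Comparison:** to the bare depside skeleton this road is shorter (one step from 3, against four for 3 to 21), and that is a real advantage. The chosen plan sets against it that the C3 carbon and the C4 OMe are delivered by construction, so no regiochemical contest remains after ring formation.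

**Alternative 2:** aryne insertion into a formamide.
- **Cut:** the C2–O and C3–CHO bonds of ring A, leading back to silyl triflate A5, which carries a C2 triflate and a C3 trimethylsilyl group on the complete depside.
- **Forward key step:** fluoride would trigger 1,2-elimination across C2–C3 of A5. N,N-Dimethylformamide A6 would add across the resulting strained triple bond with oxygen at C2 and the formyl carbon at C3, and hydrolysis would give salicylaldehyde A4.
- **Merits:** A4 stands at the aldehyde oxidation level, only a chlorite oxidation and a hydrogenolysis from 25. That is two steps closer than 21, and on this point the alternative is better.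
- **Weak points:** A5 is already a hexasubstituted benzene with every ring A carbon except the formyl group in place. Making it means assembling the depside first and then brominating, silylating and triflating ring A, which converts the existing C2 oxygen into a leaving group only to bring an oxygen back. The regiochemistry of addition is also contested: the C4 methoxy group directs the nucleophilic oxygen to C2, but the C1 acyl group directs it to C3 and crowds C2. Fluoride and the zwitterionic adduct must also coexist with the aryl ester.
- **Comparison:** the endgame is shorter, but the difficulty is moved into the precursor. The chosen plan sets against it a ring A made from acyclic pieces, with no penta- or hexasubstituted arene to prepare beforehand.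

**Alternative 3:** Brassard diene Diels–Alder reaction.
- **Cut:** C5–C6 and C1–C2 of ring A, giving the ring B but-2-ynoate A8 and the Brassard diene A9.
- **Forward key step:** cycloaddition of A9 to A8, then aromatization by loss of one alkoxy group from the ketene acetal carbon, would give the everninate depside A7.
- **Merits:** both partners are two or three steps from commercial materials, the regiochemistry of such dienes with ynoates is dependable, and the OH/OMe/CH3 pattern arrives directly. To A7 this road is at least as short as the chosen one.
- **Weak points:** A7 has hydrogen at C3. The carbon must be added afterwards by ortho-formylation between OH and OMe to give A4, in competition with C5 and with ring B, and is then oxidized. The β-methyl ynoate A8 is also a sluggish dienophile and needs heating, which the labile diene A9 tolerates poorly.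
- **Comparison:** step count is similar or slightly better for this road. The chosen plan sets against it that the C3 carbon comes with the alkyne, so no late electrophilic substitution on a doubly activated depside is needed.

Key step: step 8

## Route

Step 1
Reactants: 1 2,5-dimethylbenzene-1,3-diol (2,5-dimethylresorcinol)
Product: 2 2,4-dihydroxy-3,6-dimethylbenzoic acid
Conditions: MeOMgOCO2Me (2 M in DMF), 120 °C; then aq HCl, 0 °C
Reagents that add atoms: methoxymagnesium methyl carbonate, CO[Mg]OC(=O)OC
Why: Chelation-driven ortho-carboxylation of a resorcinol (Kolbe–Schmitt type); C2 is blocked by methyl, so the two equivalent free positions are the only sites, and the magnesium salicylate chelate holds the equilibrium on the product side until cold acidification.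

Step 2
Reactants: 2 2,4-dihydroxy-3,6-dimethylbenzoic acid
Product: 3 benzyl 2,4-dihydroxy-3,6-dimethylbenzoate
Conditions: BnBr, KHCO3, DMF, 40 °C
Reagents that add atoms: benzyl bromide, BrCc1ccccc1
Why: Carboxylate O-alkylation; hydrogencarbonate ionizes the acid but not the phenols to a useful extent, so only the ester should form.

Step 3
Reactants: 3 benzyl 2,4-dihydroxy-3,6-dimethylbenzoate; 4 bromoacetyl bromide
Product: 5 benzyl 4-(2-bromoacetoxy)-2-hydroxy-3,6-dimethylbenzoate
Conditions: pyridine, CH2Cl2, −10 °C
Reagents that add atoms: none
Why: O-acylation of the free C4 hydroxyl by an acid bromide; the C2 hydroxyl is hydrogen-bonded to the ester carbonyl and flanked on both sides, which is the usual basis of 4-O-selective acylation in depside synthesis.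

Step 4
Reactants: 5 benzyl 4-(2-bromoacetoxy)-2-hydroxy-3,6-dimethylbenzoate; 6 butane-2,3-dione
Product: 9 benzyl 2-hydroxy-3,6-dimethyl-4-{[(2E)-3-methyl-4-oxopent-2-enoyl]oxy}benzoate, via phosphonium bromide 7 (not isolated), via phosphorane 8 (not isolated)
Conditions: PPh3, CH2Cl2, rt; then Et3N, 6 (3 equiv), rt
Reagents that add atoms: none
Why: SN2 formation of the phosphonium salt, deprotonation to the ester-stabilized ylide and Wittig olefination of one carbonyl of the activated 1,2-diketone; stabilized ylides are expected to favour the E enoate (ester trans to acetyl), and excess diketone suppresses a second olefination.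

Step 5
Reactants: 9 benzyl 2-hydroxy-3,6-dimethyl-4-{[(2E)-3-methyl-4-oxopent-2-enoyl]oxy}benzoate
Product: 11 benzyl 4-{[(2E)-5-diazo-3-methyl-4-oxopent-2-enoyl]oxy}-2-hydroxy-3,6-dimethylbenzoate, via trifluoroacetyl diketone 10 (not isolated)
Conditions: LiN(SiMe3)2 (2.2 equiv), THF, −78 °C; CF3CO2CH2CF3 (excess); aq HCl work-up; then MeSO2N3, Et3N, H2O, MeCN, rt
Reagents that add atoms: methanesulfonyl azide, CS(=O)(=O)N=[N+]=[N-]
Why: Detrifluoroacetylative diazo transfer: the first equivalent of base parks the chelated phenol as its lithium salt, the second enolizes the methyl ketone kinetically, Claisen trifluoroacetylation activates that carbon, and sulfonyl azide transfer then expels the trifluoroacetyl group. Any trifluoroacetate formed on the phenol oxygen is hydrolysed in the aqueous amine medium of the transfer stage. The method is the standard entry to diazo enones, which cannot be made by diazoalkane acylation because the alkene would undergo dipolar cycloaddition.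

Step 6
Reactants: 12 trichloroethylene
Product: 13 (E)-1,2-dichloro-1-methoxyethene
Conditions: KH, MeOH, THF, 0 °C; then 12, −50 °C to rt
Reagents that add atoms: methanol, CO
Why: Base-induced elimination to dichloroacetylene followed by anti addition of methoxide and protonation, the established route from trichloroethylene to 1,2-dichlorovinyl ethers; the alkene geometry is immaterial because both chlorines are removed in the next step.

Step 7
Reactants: 13 (E)-1,2-dichloro-1-methoxyethene
Product: 16 1-methoxy-3-(triisopropylsilyloxy)prop-1-yne, via lithium methoxyacetylide 14 (not isolated), via lithium 3-methoxyprop-2-yn-1-olate 15 (not isolated)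
Conditions: n-BuLi (2.2 equiv), THF, −78 to −40 °C; (CH2O)n, −78 °C to rt; iPr3SiOTf, −78 to 0 °C; Et3N quench
Reagents that add atoms: formaldehyde (as paraformaldehyde), C=O; triisopropylsilyl trifluoromethanesulfonate, CC(C)[Si](OS(=O)(=O)C(F)(F)F)(C(C)C)C(C)C
Why: Dehydrochlorination to the chloroalkyne and chlorine–lithium exchange by the second equivalent of n-BuLi give the alkoxyacetylide, which adds to formaldehyde. Silylating the lithium alkoxide in the flask avoids isolating the acid-sensitive 3-alkoxypropargyl alcohol.

Step 8
Reactants: 11 benzyl 4-{[(2E)-5-diazo-3-methyl-4-oxopent-2-enoyl]oxy}-2-hydroxy-3,6-dimethylbenzoate; 16 1-methoxy-3-(triisopropylsilyloxy)prop-1-yne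
Product: 21 benzyl 2-hydroxy-4-{[2-hydroxy-4-methoxy-6-methyl-3-(triisopropylsilyloxymethyl)benzoyl]oxy}-3,6-dimethylbenzoate, via vinylketene 17 (not isolated), via 4-vinylcyclobutenone 18 (not isolated), via dienylketene 19 (not isolated), via cyclohexadienone 20 (not isolated)
Conditions: 16 (2.5 equiv), degassed CH2Cl2, hν (365 nm), rt; then toluene, 80 °C, dark
Reagents that add atoms: none
Why: Irradiation of the diazo ketone expels N2 and the Wolff 1,2-shift of the alkenyl group gives vinylketene 17, whose electrophilic carbonyl carbon is attacked by the alkyne carbon β to oxygen of 16, so that 2+2 cycloaddition (C2–C3 and C4–C5) gives 4-vinylcyclobutenone 18. Warming opens 18 by reversible four-electron electrocyclic cleavage to dienylketene 19; only the isomer with the alkenyl group turned inward can react further, and ring A is closed by a thermal six-electron disrotatory electrocyclization that forms C1–C2 and gives cyclohexadienone 20, which tautomerizes to phenol 21. The closest known reaction type is the Danheiser benzannulation in its photochemical diazo ketone variant with alkoxy- and siloxyalkynes, which gives resorcinol monoethers carrying the alkyne substituent between the two oxygens. No stereocentre survives, since the sp3 carbons of 18 and 20 are transient and are lost on ring opening and enolization. The required regiochemistry (OH at C2, CH2OSi at C3, OMe at C4) is fixed by the polarization of the ynol ether, and the positions of H, CH3 and the ester on C5, C6 and C1 follow from the connectivity of 17. The E alkene of 11 keeps the aryl ester turned away from the ketene, which blocks oxa-electrocyclization of 17 onto the ester carbonyl and leaves only the small hydrogen inside during closure of 19. Chemoselectivity rests on the excess of nucleophilic alkyne and on the fact that the only hydroxyls present (C2' OH and the new C2 OH) are hydrogen-bonded to ester carbonyls and flanked on both sides, so they add to the ketene slowly; light of 365 nm excites the diazo enone but not the aryl ester, which avoids photo-Fries cleavage.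

Step 9
Reactants: 21 benzyl 2-hydroxy-4-{[2-hydroxy-4-methoxy-6-methyl-3-(triisopropylsilyloxymethyl)benzoyl]oxy}-3,6-dimethylbenzoate
Product: 22 benzyl 2-hydroxy-4-{[2-hydroxy-3-(hydroxymethyl)-4-methoxy-6-methylbenzoyl]oxy}-3,6-dimethylbenzoate
Conditions: Bu4NF, AcOH, THF, 0 °C
Reagents that add atoms: none
Why: Fluoride cleavage of the primary silyl ether; acetic acid buffering keeps the medium from becoming basic enough to cleave or transpose the depside ester.

Step 10
Reactants: 22 benzyl 2-hydroxy-4-{[2-hydroxy-3-(hydroxymethyl)-4-methoxy-6-methylbenzoyl]oxy}-3,6-dimethylbenzoate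
Product: 23 benzyl 4-[(3-formyl-2-hydroxy-4-methoxy-6-methylbenzoyl)oxy]-2-hydroxy-3,6-dimethylbenzoate
Conditions: MnO2, CH2Cl2, rt
Reagents that add atoms: none
Why: MnO2 oxidation of a benzylic (salicyl) alcohol to the salicylaldehyde; the heterogeneous oxidant is selective for the benzylic position, stops at the aldehyde and tolerates hindered chelated phenols.

Step 11
Reactants: 23 benzyl 4-[(3-formyl-2-hydroxy-4-methoxy-6-methylbenzoyl)oxy]-2-hydroxy-3,6-dimethylbenzoate
Product: 24 3-{[4-(benzyloxycarbonyl)-3-hydroxy-2,5-dimethylphenoxy]carbonyl}-2-hydroxy-6-methoxy-4-methylbenzoic acid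
Conditions: NaClO2, NaH2PO4, 2-methylbut-2-ene (large excess), t-BuOH/THF/H2O, 0 °C to rt
Reagents that add atoms: sodium chlorite NaClO2, [Na+].[O-]Cl=O
Why: Pinnick chlorite oxidation of the aldehyde under buffered, mildly acidic conditions that the depside ester tolerates; the alkene scavenger removes HOCl before it can chlorinate C5 or C5', and no peroxide is present that could start a Dakin oxidation.

Step 12
Reactants: 24 3-{[4-(benzyloxycarbonyl)-3-hydroxy-2,5-dimethylphenoxy]carbonyl}-2-hydroxy-6-methoxy-4-methylbenzoic acid
Product: 25 squamatic acid, 3-[(4-carboxy-3-hydroxy-2,5-dimethylphenoxy)carbonyl]-2-hydroxy-6-methoxy-4-methylbenzoic acid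
Conditions: H2 (1 atm), Pd/C (palladium on carbon), EtOAc, rt
Reagents that add atoms: none
Why: Hydrogenolysis of the benzyl ester under neutral conditions; the aryl ester, the methyl ether and both salicylic acids are untouched, so the free depside never meets acid or base.

## Compound list

1 | 2,5-dimethylbenzene-1,3-diol (2,5-dimethylresorcinol) | Cc1cc(O)c(C)c(O)c1 | starting material
2 | 2,4-dihydroxy-3,6-dimethylbenzoic acid | Cc1cc(O)c(C)c(O)c1C(=O)O | intermediate
3 | benzyl 2,4-dihydroxy-3,6-dimethylbenzoate | Cc1cc(O)c(C)c(O)c1C(=O)OCc1ccccc1 | intermediate
4 | bromoacetyl bromide | BrCC(Br)=O | starting material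
5 | benzyl 4-(2-bromoacetoxy)-2-hydroxy-3,6-dimethylbenzoate | BrCC(=O)Oc1cc(C)c(C(=O)OCc2ccccc2)c(O)c1C | intermediate
6 | butane-2,3-dione | CC(=O)C(C)=O | starting material
7 | {2-[4-(benzyloxycarbonyl)-3-hydroxy-2,5-dimethylphenoxy]-2-oxoethyl}triphenylphosphonium bromide | [Br-].O=C(C[P+](c1ccccc1)(c1ccccc1)c1ccccc1)Oc1cc(C)c(C(=O)OCc2ccccc2)c(O)c1C | intermediate
8 | benzyl 2-hydroxy-3,6-dimethyl-4-{[(triphenylphosphoranylidene)acetyl]oxy}benzoate | O=C(C=P(c1ccccc1)(c1ccccc1)c1ccccc1)Oc1cc(C)c(C(=O)OCc2ccccc2)c(O)c1C | intermediate
9 | benzyl 2-hydroxy-3,6-dimethyl-4-{[(2E)-3-methyl-4-oxopent-2-enoyl]oxy}benzoate | CC(=O)/C(C)=C/C(=O)Oc1cc(C)c(C(=O)OCc2ccccc2)c(O)c1C | intermediate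
10 | benzyl 2-hydroxy-3,6-dimethyl-4-{[(2E)-7,7,7-trifluoro-3-methyl-4,6-dioxohept-2-enoyl]oxy}benzoate | O=C(CC(=O)/C(C)=C/C(=O)Oc1cc(C)c(C(=O)OCc2ccccc2)c(O)c1C)C(F)(F)F | intermediate
11 | benzyl 4-{[(2E)-5-diazo-3-methyl-4-oxopent-2-enoyl]oxy}-2-hydroxy-3,6-dimethylbenzoate | [N-]=[N+]=CC(=O)/C(C)=C/C(=O)Oc1cc(C)c(C(=O)OCc2ccccc2)c(O)c1C | intermediate
12 | trichloroethylene | ClC=C(Cl)Cl | starting material
13 | (E)-1,2-dichloro-1-methoxyethene | CO/C(Cl)=C\Cl | intermediate
14 | lithium methoxyacetylide | [Li]C#COC | intermediate
15 | lithium 3-methoxyprop-2-yn-1-olate | [Li+].[O-]CC#COC | intermediate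
16 | 1-methoxy-3-(triisopropylsilyloxy)prop-1-yne | COC#CCO[Si](C(C)C)(C(C)C)C(C)C | intermediate
17 | benzyl 2-hydroxy-3,6-dimethyl-4-{[(2E)-3-methyl-5-oxopenta-2,4-dienoyl]oxy}benzoate (vinylketene) | O=C=C/C(C)=C/C(=O)Oc1cc(C)c(C(=O)OCc2ccccc2)c(O)c1C | intermediate
18 | benzyl 2-hydroxy-4-({(2E)-3-[2-methoxy-4-oxo-3-(triisopropylsilyloxymethyl)cyclobut-2-en-1-yl]but-2-enoyl}oxy)-3,6-dimethylbenzoate (racemic) | COC1=C(CO[Si](C(C)C)(C(C)C)C(C)C)C(=O)C1/C(C)=C/C(=O)Oc1cc(C)c(C(=O)OCc2ccccc2)c(O)c1C | intermediate
19 | benzyl 2-hydroxy-4-{[(2E,4E)-5-methoxy-3-methyl-7-oxo-6-(triisopropylsilyloxymethyl)hepta-2,4,6-trienoyl]oxy}-3,6-dimethylbenzoate (dienylketene, alkenyl group cis to the ketene-bearing carbon) | O=C=C(CO[Si](C(C)C)(C(C)C)C(C)C)/C(OC)=C\C(C)=C\C(=O)Oc1cc(C)c(C(=O)OCc2ccccc2)c(O)c1C | intermediate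
20 | benzyl 2-hydroxy-4-{[4-methoxy-6-methyl-2-oxo-3-(triisopropylsilyloxymethyl)cyclohexa-3,5-diene-1-carbonyl]oxy}-3,6-dimethylbenzoate (racemic) | COC1=C(CO[Si](C(C)C)(C(C)C)C(C)C)C(=O)C(C(=O)Oc2cc(C)c(C(=O)OCc3ccccc3)c(O)c2C)C(C)=C1 | intermediate
21 | benzyl 2-hydroxy-4-{[2-hydroxy-4-methoxy-6-methyl-3-(triisopropylsilyloxymethyl)benzoyl]oxy}-3,6-dimethylbenzoate | COc1cc(C)c(C(=O)Oc2cc(C)c(C(=O)OCc3ccccc3)c(O)c2C)c(O)c1CO[Si](C(C)C)(C(C)C)C(C)C | intermediate
22 | benzyl 2-hydroxy-4-{[2-hydroxy-3-(hydroxymethyl)-4-methoxy-6-methylbenzoyl]oxy}-3,6-dimethylbenzoate | COc1cc(C)c(C(=O)Oc2cc(C)c(C(=O)OCc3ccccc3)c(O)c2C)c(O)c1CO | intermediate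
23 | benzyl 4-[(3-formyl-2-hydroxy-4-methoxy-6-methylbenzoyl)oxy]-2-hydroxy-3,6-dimethylbenzoate | COc1cc(C)c(C(=O)Oc2cc(C)c(C(=O)OCc3ccccc3)c(O)c2C)c(O)c1C=O | intermediate
24 | 3-{[4-(benzyloxycarbonyl)-3-hydroxy-2,5-dimethylphenoxy]carbonyl}-2-hydroxy-6-methoxy-4-methylbenzoic acid | COc1cc(C)c(C(=O)Oc2cc(C)c(C(=O)OCc3ccccc3)c(O)c2C)c(O)c1C(=O)O | intermediate
25 | squamatic acid, 3-[(4-carboxy-3-hydroxy-2,5-dimethylphenoxy)carbonyl]-2-hydroxy-6-methoxy-4-methylbenzoic acid | COc1cc(C)c(C(=O)Oc2cc(C)c(C(=O)O)c(O)c2C)c(O)c1C(=O)O | target

## Step count and least certain steps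

Total: 12 steps. Longest linear sequence: 10 steps (steps 1–5 and 8–12); the alkyne branch (steps 6–7) joins at step 8.

**Step 8 (key step).** The most likely failure is light-induced E-to-Z isomerization of the enoate double bond of 11 or 17, after which the ketene closes onto the ester carbonyl instead of adding the alkyne. Further risks are dipolar cycloaddition of the diazo group to the electron-poor alkene of a second molecule during concentration or storage, and incomplete thermal opening of the alkoxy-substituted cyclobutenone. The cause is that 11 combines a diazo ketone with a doubly activated, photoisomerizable alkene. The fallback gives up the benzannulation and uses a classical depside condensation, setting out from 3 and returning at 23. Commercially available 2-hydroxy-4-methoxy-6-methylbenzoic acid F1 would be benzylated (BnBr, KHCO3, DMF) to benzyl 2-hydroxy-4-methoxy-6-methylbenzoate F2. Rieche formylation of F2 ortho to the phenol (Cl2CHOMe, TiCl4, CH2Cl2) should give benzyl 3-formyl-2-hydroxy-4-methoxy-6-methylbenzoate F3; any C5 isomer would be removed at this cheap stage. Brief hydrogenolysis of F3 (H2, Pd/C, EtOAc), stopped as soon as the benzyl ester is consumed so that the chelated formyl group is not reduced, would free 3-formyl-2-hydroxy-4-methoxy-6-methylbenzoic acid F4. Condensation of F4 with the C4 hydroxyl of 3 through the mixed anhydride formed with (CF3CO)2O in toluene would give 23.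

**Step 5.** The most likely failure is loss of the aryl ester through attack by amide, enolate or trifluoroethoxide, or conjugate addition of the ketone enolate to the enedioyl system of a second molecule. The cause is that 9 is both an activated ester and a strong Michael acceptor; the dianion may also be poorly soluble at −78 °C. The fallback avoids strong base, setting out from 9 and returning at 11. Soft enolization (Me3SiOTf, Et3N, CH2Cl2) would give benzyl 3,6-dimethyl-4-{[(2E)-3-methyl-4-(trimethylsilyloxy)penta-2,4-dienoyl]oxy}-2-(trimethylsilyloxy)benzoate F5. Treatment of F5 with N-bromosuccinimide at −78 °C followed by aqueous work-up would give benzyl 4-{[(2E)-5-bromo-3-methyl-4-oxopent-2-enoyl]oxy}-2-hydroxy-3,6-dimethylbenzoate F6. N,N'-Ditosylhydrazine with DBU in THF at 0 °C would then convert the bromomethyl ketone F6 into the diazo ketone 11 by N-alkylation and double sulfinate elimination.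

**Step 7.** The most likely failure is decomposition of the ynol ether under Lewis acid (silyl triflate) or protic activation, by hydration or rearrangement of the propargylic system. Incomplete depolymerization of the aldehyde source would also leave acetylide 14 unconsumed, and its carbon would be lost as volatile material on work-up. The fallback sets out from 13 and returns at 16. Acetylide 14 would be generated as in the route and alkylated directly with commercial chloromethyl triisopropylsilyl ether (SN2 at an α-chloro ether). This forms the C–C bond and brings in the silyl ether in one event, with no alkoxide and no silyl triflate; it makes no compound outside the list.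

**Step 4.** The most likely failure is erosion of E selectivity, consumption of the ylide by a second olefination or by proton transfer from the phenol, or cleavage of the aryl ester at the phosphonium stage. The fallback sets out from 3 and returns at 9. Diketone 6 would be olefinated with commercial tert-butyl (triphenylphosphoranylidene)acetate to tert-butyl (2E)-3-methyl-4-oxopent-2-enoate F7, where isomers can be separated on a simple compound. Cleavage of F7 with CF3CO2H would give (2E)-3-methyl-4-oxopent-2-enoic acid F8. Carbodiimide esterification of F8 with the C4 hydroxyl of 3 (dicyclohexylcarbodiimide, catalytic 4-dimethylaminopyridine, CH2Cl2, 0 °C) would give 9.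

**Step 1.** The most likely failure is incomplete carboxylation, or decarboxylation of 2 during acidification. The position is flanked by a methyl group, and the equilibrium favours the acid only while the magnesium chelate is intact. The fallback sets out from 1 and returns at 2. Vilsmeier–Haack formylation of 1 (POCl3, DMF, then water) would give 2,4-dihydroxy-3,6-dimethylbenzaldehyde F9, and chlorite oxidation of F9 (NaClO2, sulfamic acid, aqueous dioxane) would give 2.

## Further compounds

F1 | step 8 | 2-hydroxy-4-methoxy-6-methylbenzoic acid | COc1cc(C)c(C(=O)O)c(O)c1
F2 | step 8 | benzyl 2-hydroxy-4-methoxy-6-methylbenzoate | COc1cc(C)c(C(=O)OCc2ccccc2)c(O)c1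
F3 | step 8 | benzyl 3-formyl-2-hydroxy-4-methoxy-6-methylbenzoate | COc1cc(C)c(C(=O)OCc2ccccc2)c(O)c1C=O
F4 | step 8 | 3-formyl-2-hydroxy-4-methoxy-6-methylbenzoic acid | COc1cc(C)c(C(=O)O)c(O)c1C=O
F5 | step 5 | benzyl 3,6-dimethyl-4-{[(2E)-3-methyl-4-(trimethylsilyloxy)penta-2,4-dienoyl]oxy}-2-(trimethylsilyloxy)benzoate | C=C(O[Si](C)(C)C)/C(C)=C/C(=O)Oc1cc(C)c(C(=O)OCc2ccccc2)c(O[Si](C)(C)C)c1C
F6 | step 5 | benzyl 4-{[(2E)-5-bromo-3-methyl-4-oxopent-2-enoyl]oxy}-2-hydroxy-3,6-dimethylbenzoate | BrCC(=O)/C(C)=C/C(=O)Oc1cc(C)c(C(=O)OCc2ccccc2)c(O)c1C
F0 | step 7 | none | none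
F7 | step 4 | tert-butyl (2E)-3-methyl-4-oxopent-2-enoate | CC(=O)/C(C)=C/C(=O)OC(C)(C)C
F8 | step 4 | (2E)-3-methyl-4-oxopent-2-enoic acid | CC(=O)/C(C)=C/C(=O)O
F9 | step 1 | 2,4-dihydroxy-3,6-dimethylbenzaldehyde | Cc1cc(O)c(C)c(O)c1C=O
A1 | alternative 1 | benzyl 4-[(2,4-dihydroxy-6-methylbenzoyl)oxy]-2-hydroxy-3,6-dimethylbenzoate | Cc1cc(O)cc(O)c1C(=O)Oc1cc(C)c(C(=O)OCc2ccccc2)c(O)c1C
A2 | alternative 1 | 2,2-dimethyl-6-(2,4-dioxopentyl)-4H-1,3-dioxin-4-one | CC(=O)CC(=O)CC1=CC(=O)OC(C)(C)O1
A3 | alternative 1 | benzyl 2-hydroxy-3,6-dimethyl-4-[(3,5,7-trioxooctanoyl)oxy]benzoate | CC(=O)CC(=O)CC(=O)CC(=O)Oc1cc(C)c(C(=O)OCc2ccccc2)c(O)c1C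
A4 | alternative 2 | benzyl 2-(benzyloxy)-4-[(3-formyl-2-hydroxy-4-methoxy-6-methylbenzoyl)oxy]-3,6-dimethylbenzoate | COc1cc(C)c(C(=O)Oc2cc(C)c(C(=O)OCc3ccccc3)c(OCc3ccccc3)c2C)c(O)c1C=O
A5 | alternative 2 | benzyl 2-(benzyloxy)-4-{[4-methoxy-6-methyl-2-(trifluoromethanesulfonyloxy)-3-(trimethylsilyl)benzoyl]oxy}-3,6-dimethylbenzoate | COc1cc(C)c(C(=O)Oc2cc(C)c(C(=O)OCc3ccccc3)c(OCc3ccccc3)c2C)c(OS(=O)(=O)C(F)(F)F)c1[Si](C)(C)C
A6 | alternative 2 | N,N-dimethylformamide | CN(C)C=O
A7 | alternative 3 | benzyl 2-(benzyloxy)-4-[(2-hydroxy-4-methoxy-6-methylbenzoyl)oxy]-3,6-dimethylbenzoate | COc1cc(C)c(C(=O)Oc2cc(C)c(C(=O)OCc3ccccc3)c(OCc3ccccc3)c2C)c(O)c1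
A8 | alternative 3 | benzyl 2-(benzyloxy)-4-(but-2-ynoyloxy)-3,6-dimethylbenzoate | CC#CC(=O)Oc1cc(C)c(C(=O)OCc2ccccc2)c(OCc2ccccc2)c1C
A9 | alternative 3 | 1,3-dimethoxy-1-(trimethylsilyloxy)buta-1,3-diene | COC(=C)C=C(OC)O[Si](C)(C)C
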